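If the second substrate were a one-for-one partner of the starting material, the dawn run would end with a leftover. Its second substrate is 67.0% of the starting material, so about a third of the starting material should stay unconverted. Yet target and isomer of the product together stand at 102% of the charge after 2.50 d.

| flask | starting material | second substrate | enzyme | remark | time |
|---|---|---|---|---|---|
| midnight | 10 mM | 10 mM | 1 µM | run made earlier |  |
| dawn | 10 mM | 6.7 mM | 1 µM | run made earlier |  |
| summer | 10 mM | 15 mM | 1 µM | run made earlier |  |
| ochre | 10 mM | 10.0 mM | 1.0 µM | everything together at the start | 2.0 d |
| green | 10 mM (fed, over 30 h) | 10.0 mM | 1.0 µM | all else is in the flask from the start; the feed brings no volume worth counting | 2.0 d |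
| teal | 10 mM (fed, over 3.0 h) | 10.0 mM | 1.0 µM | all else is in the flask from the start; the feed brings no volume worth counting | 2.0 d |
| grey | 10 mM | 10.0 mM (fed, over 30 h) | 1.0 µM | all else is in the flask from the start; the feed brings no volume worth counting | 2.0 d |

midnight run (percent of the starting material charged)

| time / h | target / % | isomer of the product / % |
|---|---|---|
| 5.00 | 19 | 0 |
| 10.0 | 39 | 3 |
| 15.0 | 55 | 11 |
| 20.0 | 62 | 7 |
| 25.0 | 74 | 15 |
| 30.0 | 74 | 21 |

dawn run (percent of the starting material charged)

| time / d | target / % | isomer of the product / % |
|---|---|---|
| 0.208 | 23 | 0 |
| 0.333 | 31 | 1 |
| 0.500 | 44 | 4 |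
| 0.833 | 65 | 12 |
| 1.67 | 67 | 27 |
| 2.50 | 55 | 47 |

summer run (percent of the starting material charged)

| time / d | target / % | isomer of the product / % |
|---|---|---|
| 0.208 | 21 | 1 |
| 0.333 | 31 | 5 |
| 0.500 | 42 | 5 |
| 0.833 | 63 | 12 |
| 1.67 | 69 | 36 |
| 2.50 | 51 | 46 |

(each reading ± 2 percentage points)

- the numbers in the tables scatter by 2 percentage points (one standard deviation)

* the flask that comes out highest in share of target in target plus isomer of the product, or "all alike" when all lie within 1.5 percentage points (ochre / green / teal / grey / all alike)
* share of target in target plus isomer of the product at the end, ochre
* share of target in target plus isomer of the product at the end, green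
* share of target in target plus isomer of the product at the end, teal
* share of target in target plus isomer of the product at the end, grey

The two numbers go together once we stop pairing the two substances. At 20.0 h, target plus isomer is 77.0% in dawn, 69.0% in midnight and 75.0% in summer, with no trend along the second substrate. So we take their mean, 73.7%, as one steady pace. From it we define the clearing time, the zero-order lifetime of the charge: the time the enzyme needs to turn the whole charge at that pace, 27.1 h.

Now we hold each feed against it. Teal's feed of 3.0 h is much shorter than the clearing time, so we expect teal to follow ochre. Green's feed of 30 h is longer than the clearing time, so we expect green's last target to come later than ochre's. With the end of the run held at 2.0 d, later target has less time to drain, and the dawn run's target reads 67% at 1.67 d and 55% at 2.50 d. Grey's starting material goes in at the start, as in ochre, so we place grey with ochre, less firmly, since its fed second substrate begins below the 6.7 mM of the dawn run, the lowest charge tried.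

The forecast gave ochre 61.5%, green 63.5%, teal 61.6% and grey 62.5%, and named green, holding that in teal “the feed outruns the enzyme”.

The flasks gave ochre 59.4%, green 65.2%, teal 59.7% and grey 59.0%.

    starting material + enzyme ⇌ complex A (K = 5900 L mol⁻¹, k = 320 L mol⁻¹ s⁻¹)
    complex A → enzyme + target (k = 0.130 s⁻¹)
    second substrate + enzyme ⇌ complex B (K = 73.0 L mol⁻¹, k = 1900 L mol⁻¹ s⁻¹)
    complex B → enzyme + second product (k = 0.250 s⁻¹)
    target ⇌ isomer of the product (K = 1.80, k = 5.20 × 10⁻⁶ s⁻¹)

At the end of its feed, 1.25 d, green still held 18.4% of its starting material. For a neighbour of grey charged with 25 mM of starting material, the charge is 2.50 times grey's, so at the same pace in concentration the clearing time reckons to 67.9 h, longer than the 2.0 d of the run. That neighbour ended at 2.00 d with 16.6% of its starting material still there.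

The earlier runs and the new flask are calculated with made-up constants, and the scatter is random.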